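The cyclobutane is disconnected across C1–C4 and C2–C3 into two cyclic anhydrides: 2,3-dimethylmaleic anhydride supplies the adjacent quaternary carbons C1 and C2 with their methyl groups, maleic anhydride supplies the CH carbons C3 and C4. One sensitised crossed [2+2] photocycloaddition forms both ring bonds, the four-membered ring and all four stereocentres, because the target's cis-C1/C2 pyrone pair and cis-C3/C4 acid pair lie on opposite faces of the cyclobutane, exactly the anti-fused dianhydride. Both precursors are purchased and used unmodified. Afterwards the C3/C4 anhydride becomes a di-tert-butyl ester, while the hindered C1/C2 anhydride is reduced to a dialdehyde and grown into the two 4-methoxy-3-methyl-2-pyrones.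

Key step: step 1

Assumption: the target SMILES encodes a meso compound (both CO2H groups cis to both methyl groups, both pyrones on the other face), so no absolute stereocontrol is needed; desymmetrised compounds (4, 6, 7, F7) are racemic and drawn as one enantiomer.

Step 1
Reactants: 1 2,3-dimethylmaleic anhydride; 2 maleic anhydride
Product: 3 cis,trans,cis-1,2-dimethylcyclobutane-1,2,3,4-tetracarboxylic 1,2:3,4-dianhydride
Conditions: hν (365 nm), benzophenone (0.2 equiv), 2 (4 equiv), EtOAc, N2, 20 °C
Reagents that add atoms: none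
Why: Benzophenone, the only strong absorber at this wavelength, hands its triplet energy to an anhydride, whose excited C=C bonds through one carbon to the alkene of the partner to give a triplet 1,4-biradical that, once spin-inverted, collapses to the second bond, so that C1–C4 and C2–C3 are formed in one operation. The closest known reaction type is the sensitised [2+2] photodimerisation of maleic anhydride and its alkylated congeners to cis,trans,cis cyclobutane dianhydrides. The cyclobutane is closed stepwise, by recombination of the 1,4-biradical, as the central ring of a tricycle. C1/C2 and C3/C4 are each cis because each pair stays locked in its five-membered anhydride (a trans-fused bicyclo[3.2.0] ring is out of reach, and 1 can neither isomerise nor enolise), and the two pairs come out anti because ring closure takes place in the biradical conformer that keeps the two carbonyl-rich rings on opposite faces, the arrangement of least steric and electrostatic repulsion. The step needs crossed rather than homo coupling: a fourfold excess of unhindered 2 should make the triplet of tetrasubstituted 1 meet 2 rather than a second, hindered molecule of 1, and the sparingly soluble homodimer of 2 should be the only by-product to remove, by fractional crystallisation.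

Step 2
Reactants: 3 cis,trans,cis-1,2-dimethylcyclobutane-1,2,3,4-tetracarboxylic 1,2:3,4-dianhydride
Product: 5 di-tert-butyl 1,5-dimethyl-2,4-dioxo-3-oxabicyclo[3.2.0]heptane-6,7-dicarboxylate, via monoester acid 4 (not isolated)
Conditions: t-BuOH (5 equiv), DMAP (0.3 equiv), Et3N, CH2Cl2, rt to 40 °C; then Boc2O (1.5 equiv), rt
Reagents that add atoms: tert-butanol, CC(C)(C)O; di-tert-butyl dicarbonate (Boc2O), CC(C)(C)OC(=O)OC(=O)OC(C)(C)C
Why: DMAP-catalysed alcoholysis of an anhydride followed by Boc2O/DMAP tert-butyl esterification of the liberated acid: tert-butanol should open only the C3/C4 anhydride, whose carbonyls hang on CH carbons, whereas the C1/C2 anhydride is shielded by two quaternary carbons and held shut by the Thorpe–Ingold effect, and no stereocentre is touched under these weakly basic conditions.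

Step 3
Reactants: 5 di-tert-butyl 1,5-dimethyl-2,4-dioxo-3-oxabicyclo[3.2.0]heptane-6,7-dicarboxylate
Product: 7 di-tert-butyl 1,5-dimethyl-2-oxo-3-oxabicyclo[3.2.0]heptane-6,7-dicarboxylate, via hydroxy acid 6 (not isolated)
Conditions: NaBH4, THF, 0 °C to rt; then aq. citric acid, rt
Reagents that add atoms: none
Why: NaBH4 reduction of a cyclic anhydride to a γ-lactone: hydride takes one of the two equivalent carbonyls to the hydroxymethyl stage, the carboxylate left behind resists borohydride and the hydroxy acid lactonises on acidification (cis groups on adjacent quaternary carbons), while tert-butyl esters are inert to NaBH4 and no stereocentre is altered.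

Step 4
Reactants: 7 di-tert-butyl 1,5-dimethyl-2-oxo-3-oxabicyclo[3.2.0]heptane-6,7-dicarboxylate
Product: 8 di-tert-butyl 3,4-bis(hydroxymethyl)-3,4-dimethylcyclobutane-1,2-dicarboxylate
Conditions: LiBH4, THF, 0 °C to rt
Reagents that add atoms: none
Why: Chemoselective LiBH4 reduction of a lactone to a 1,4-diol: the lactone is far more electrophilic than the two tert-butyl esters, which LiBH4 attacks only slowly, and the new hydroxymethyl groups lie trans to the esters so that they cannot lactonise onto them.

Step 5
Reactants: 8 di-tert-butyl 3,4-bis(hydroxymethyl)-3,4-dimethylcyclobutane-1,2-dicarboxylate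
Product: 9 di-tert-butyl 3,4-diformyl-3,4-dimethylcyclobutane-1,2-dicarboxylate
Conditions: (COCl)2, DMSO, CH2Cl2, −78 °C; Et3N, −78 to 0 °C
Reagents that add atoms: none
Why: Swern oxidation: both primary alcohols are converted into alkoxysulfonium ions before Et3N is added, so the dialdehyde should form without a hydroxy aldehyde (lactol) stage that could be oxidised on to the lactone, and aldehydes on quaternary carbons cannot enolise or epimerise.

Step 6
Reactants: 9 di-tert-butyl 3,4-diformyl-3,4-dimethylcyclobutane-1,2-dicarboxylate; 10 methyl 2-methylacetoacetate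
Product: 12 di-tert-butyl 3,4-bis(1-hydroxy-5-methoxy-4-methyl-3,5-dioxopentyl)-3,4-dimethylcyclobutane-1,2-dicarboxylate, via ketoester dianion 11 (not isolated)
Conditions: 10 (4.4 equiv), NaH, THF, 0 °C; n-BuLi, 0 °C; then 9, −78 to −20 °C; AcOH, −78 °C
Reagents that add atoms: none
Why: γ-Selective aldol addition of a β-keto ester dianion (Weiler dianion): the terminal carbanion of 11 adds to the non-enolisable, neopentyl-type aldehydes, excess dianion and warming should carry the second addition through the open form of any lactolate formed after the first, and the new carbinol and side-chain C2 centres are left uncontrolled because steps 7 and 8 erase them.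

Step 7
Reactants: 12 di-tert-butyl 3,4-bis(1-hydroxy-5-methoxy-4-methyl-3,5-dioxopentyl)-3,4-dimethylcyclobutane-1,2-dicarboxylate
Product: 13 di-tert-butyl 3,4-bis(5-methoxy-4-methyl-3,5-dioxopentanoyl)-3,4-dimethylcyclobutane-1,2-dicarboxylate
Conditions: Dess–Martin periodinane, CH2Cl2, 0 °C to rt
Reagents that add atoms: none
Why: Dess–Martin oxidation of secondary alcohols to ketones under neutral conditions, which β-keto esters, tert-butyl esters and the ring stereocentres tolerate, and which should deliver the 3,5-diketo esters as their enols.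

Step 8
Reactants: 13 di-tert-butyl 3,4-bis(5-methoxy-4-methyl-3,5-dioxopentanoyl)-3,4-dimethylcyclobutane-1,2-dicarboxylate
Product: 14 di-tert-butyl 3,4-bis(4-hydroxy-3-methyl-2-oxo-2H-pyran-6-yl)-3,4-dimethylcyclobutane-1,2-dicarboxylate
Conditions: DBU (5 equiv), toluene, rt to 60 °C; dilute aq. HCl work-up
Reagents that add atoms: none
Why: Base-mediated enol lactonisation of a 3,5-diketo ester, the standard 4-hydroxy-2-pyrone synthesis: the enolate oxygen of the carbonyl bound to the cyclobutane attacks the methyl ester in a 6-exo-trig acyl substitution with loss of methanol, and excess DBU keeps both diketone arms enolised so that neither ketone should be electrophilic enough for a cross-arm aldol reaction.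

Step 9
Reactants: 14 di-tert-butyl 3,4-bis(4-hydroxy-3-methyl-2-oxo-2H-pyran-6-yl)-3,4-dimethylcyclobutane-1,2-dicarboxylate
Product: 15 di-tert-butyl 3,4-bis(4-methoxy-3-methyl-2-oxo-2H-pyran-6-yl)-3,4-dimethylcyclobutane-1,2-dicarboxylate
Conditions: Me2SO4, K2CO3, acetone, rt to 50 °C
Reagents that add atoms: dimethyl sulfate, COS(=O)(=O)OC
Why: O-Methylation of 4-hydroxy-2-pyrones with Me2SO4 and K2CO3 in acetone, which for 3-alkyl-4-hydroxy-2-pyrones without a 5-substituent is known to favour the 4-methoxy-2-pyrone over the 2-methoxy-4-pyrone isomer, while tert-butyl esters and the cis CH centres are unaffected by the weak base.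

Step 10
Reactants: 15 di-tert-butyl 3,4-bis(4-methoxy-3-methyl-2-oxo-2H-pyran-6-yl)-3,4-dimethylcyclobutane-1,2-dicarboxylate
Product: 16 3,4-bis(4-methoxy-3-methyl-2-oxo-2H-pyran-6-yl)-3,4-dimethylcyclobutane-1,2-dicarboxylic acid (target)
Conditions: CF3CO2H/CH2Cl2 (1:2), rt
Reagents that add atoms: none
Why: Acidolysis of tert-butyl esters (alkyl–oxygen cleavage through the tert-butyl cation, released as isobutene), which should leave the methoxypyrones untouched and, being base-free, cannot epimerise the cis C3/C4 centres.

Compound list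
1 | 2,3-dimethylmaleic anhydride | CC1=C(C)C(=O)OC1=O | starting material
2 | maleic anhydride | O=C1OC(=O)C=C1 | starting material
3 | cis,trans,cis-1,2-dimethylcyclobutane-1,2,3,4-tetracarboxylic 1,2:3,4-dianhydride (meso, anhydride rings on opposite faces) | O1C(=O)[C@@]2(C)[C@H](C(=O)O3)[C@H](C3=O)[C@@]2(C)C1=O | intermediate
4 | 7-(tert-butoxycarbonyl)-1,5-dimethyl-2,4-dioxo-3-oxabicyclo[3.2.0]heptane-6-carboxylic acid (racemic; ester and acid cis to each other and to both methyls, trans to the anhydride ring) | O1C(=O)[C@@]2(C)[C@H](C(=O)OC(C)(C)C)[C@H](C(=O)O)[C@@]2(C)C1=O | intermediate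
5 | di-tert-butyl 1,5-dimethyl-2,4-dioxo-3-oxabicyclo[3.2.0]heptane-6,7-dicarboxylate (meso; esters cis to the methyls, trans to the anhydride ring) | O1C(=O)[C@@]2(C)[C@H](C(=O)OC(C)(C)C)[C@H](C(=O)OC(C)(C)C)[C@@]2(C)C1=O | intermediate
6 | 2,3-bis(tert-butoxycarbonyl)-4-(hydroxymethyl)-1,4-dimethylcyclobutane-1-carboxylic acid (racemic; CH2OH and CO2H cis, both trans to the esters) | OC[C@@]2(C)[C@H](C(=O)OC(C)(C)C)[C@H](C(=O)OC(C)(C)C)[C@@]2(C)C(=O)O | intermediate
7 | di-tert-butyl 1,5-dimethyl-2-oxo-3-oxabicyclo[3.2.0]heptane-6,7-dicarboxylate (racemic; cis-fused lactone trans to the esters) | O1C[C@@]2(C)[C@H](C(=O)OC(C)(C)C)[C@H](C(=O)OC(C)(C)C)[C@@]2(C)C1=O | intermediate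
8 | di-tert-butyl 3,4-bis(hydroxymethyl)-3,4-dimethylcyclobutane-1,2-dicarboxylate (meso; esters cis to each other and to both methyls) | OC[C@@]2(C)[C@H](C(=O)OC(C)(C)C)[C@H](C(=O)OC(C)(C)C)[C@@]2(C)CO | intermediate
9 | di-tert-butyl 3,4-diformyl-3,4-dimethylcyclobutane-1,2-dicarboxylate (meso; formyl groups cis, trans to the esters) | O=C[C@@]2(C)[C@H](C(=O)OC(C)(C)C)[C@H](C(=O)OC(C)(C)C)[C@@]2(C)C=O | intermediate
10 | methyl 2-methylacetoacetate (methyl 2-methyl-3-oxobutanoate) | CC(=O)C(C)C(=O)OC | starting material
11 | sodium lithium 1,3-dienolate (dianion) of methyl 2-methylacetoacetate | [Na+].[Li+].C=C([O-])C(C)=C([O-])OC | intermediate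
12 | di-tert-butyl 3,4-bis(1-hydroxy-5-methoxy-4-methyl-3,5-dioxopentyl)-3,4-dimethylcyclobutane-1,2-dicarboxylate (ring configuration as in 9; side-chain centres as a mixture) | COC(=O)C(C)C(=O)CC(O)[C@@]2(C)[C@H](C(=O)OC(C)(C)C)[C@H](C(=O)OC(C)(C)C)[C@@]2(C)C(O)CC(=O)C(C)C(=O)OC | intermediate
13 | di-tert-butyl 3,4-bis(5-methoxy-4-methyl-3,5-dioxopentanoyl)-3,4-dimethylcyclobutane-1,2-dicarboxylate (side-chain C4 centres as a mixture) | COC(=O)C(C)C(=O)CC(=O)[C@@]2(C)[C@H](C(=O)OC(C)(C)C)[C@H](C(=O)OC(C)(C)C)[C@@]2(C)C(=O)CC(=O)C(C)C(=O)OC | intermediate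
14 | di-tert-butyl 3,4-bis(4-hydroxy-3-methyl-2-oxo-2H-pyran-6-yl)-3,4-dimethylcyclobutane-1,2-dicarboxylate (meso) | Oc1cc([C@@]2(C)[C@H](C(=O)OC(C)(C)C)[C@H](C(=O)OC(C)(C)C)[C@@]2(C)c2cc(O)c(C)c(=O)o2)oc(=O)c1C | intermediate
15 | di-tert-butyl 3,4-bis(4-methoxy-3-methyl-2-oxo-2H-pyran-6-yl)-3,4-dimethylcyclobutane-1,2-dicarboxylate (meso) | COc1cc([C@@]2(C)[C@H](C(=O)OC(C)(C)C)[C@H](C(=O)OC(C)(C)C)[C@@]2(C)c2cc(OC)c(C)c(=O)o2)oc(=O)c1C | intermediate
16 | 3,4-bis(4-methoxy-3-methyl-2-oxo-2H-pyran-6-yl)-3,4-dimethylcyclobutane-1,2-dicarboxylic acid (CNP0574758.1; acids cis to each other and to both methyls) | COc1cc([C@@]2(C)[C@H](C(=O)O)[C@H](C(=O)O)[C@@]2(C)c2cc(OC)c(C)c(=O)o2)oc(=O)c1C | target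

Total step count: 10. Longest linear sequence: 10 steps (1 and 2 to 16; 10 enters at step 6).

Steps most likely to fail

Step 6. After the first addition the lithium alkoxide can close onto the neighbouring cis-formyl group, and the resulting lactolate may resist the second addition, so that mono-adducts accumulate. The fallback sets out from 9 and 10 and comes back at 12. 10 would be O-silylated (Me3SiCl, Et3N) to methyl 2-methyl-3-(trimethylsilyloxy)but-2-enoate F1 and then deprotonated and silylated again (LiN(iPr)2, Me3SiCl, THF, −78 °C) to 1-methoxy-2-methyl-1,3-bis(trimethylsilyloxy)buta-1,3-diene F2. F2 would be added to both aldehydes of 9 under BF3·OEt2 in CH2Cl2 at −78 °C (two-directional vinylogous Mukaiyama aldol), where the aldolate oxygen is bound to boron or silicon and is not free to attack the second formyl group. Aqueous work-up would remove the silyl groups and give 12.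

Step 8. Under base the activated methylene of one diketone arm can condense with the 1,4-related ketone of the other arm (five-membered aldol or Knoevenagel closure) in competition with lactonisation. The fallback sets out from 9 and comes back at 14. 2,2,5,6-Tetramethyl-4H-1,3-dioxin-4-one F3 (made from tert-butyl 2-methylacetoacetate, acetone, Ac2O and H2SO4) would be deprotonated at its 6-methyl group (LiN(iPr)2, THF, −78 °C) and added to 9 to give the bis(2-hydroxyalkyl)dioxinone F4. Dess–Martin oxidation would give the bis(2-oxoalkyl)dioxinone F5. Heating F5 in toluene at 110 °C would expel acetone and let each acylketene be captured by the enol of its own neighbouring ketone, closing both 4-hydroxy-2-pyrones of 14 with no base present.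

Step 1. Homodimerisation of either anhydride may outrun the crossed addition, or the three dimers may co-crystallise and defeat separation. The fallback sets out from 1 and comes back at 3. 1 would be irradiated with benzophenone in the presence of excess 2,5-dihydrofuran, a cis-locked alkene that cannot be sensitised or dimerise, to give the anti-fused tetrahydrofuran anhydride F6. RuCl3 (cat.)/NaIO4 would oxidise the ether to the γ-lactone F7. Saponification and KMnO4 oxidation in aqueous NaOH, followed by acidification, would give cis,trans,cis-1,2-dimethylcyclobutane-1,2,3,4-tetracarboxylic acid F8. Ac2O at reflux would then close both anhydrides to 3.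

Further compounds
F1 | step 6 | methyl 2-methyl-3-(trimethylsilyloxy)but-2-enoate | COC(=O)C(C)=C(C)O[Si](C)(C)C
F2 | step 6 | 1-methoxy-2-methyl-1,3-bis(trimethylsilyloxy)buta-1,3-diene | COC(O[Si](C)(C)C)=C(C)C(=C)O[Si](C)(C)C
F3 | step 8 | 2,2,5,6-tetramethyl-4H-1,3-dioxin-4-one | CC1=C(C)C(=O)OC(C)(C)O1
F4 | step 8 | di-tert-butyl 3,4-bis[1-hydroxy-2-(2,2,5-trimethyl-4-oxo-4H-1,3-dioxin-6-yl)ethyl]-3,4-dimethylcyclobutane-1,2-dicarboxylate (carbinol centres as a mixture) | CC1=C(CC(O)[C@@]2(C)[C@H](C(=O)OC(C)(C)C)[C@H](C(=O)OC(C)(C)C)[C@@]2(C)C(O)CC2=C(C)C(=O)OC(C)(C)O2)OC(C)(C)OC1=O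
F5 | step 8 | di-tert-butyl 3,4-bis[(2,2,5-trimethyl-4-oxo-4H-1,3-dioxin-6-yl)acetyl]-3,4-dimethylcyclobutane-1,2-dicarboxylate | CC1=C(CC(=O)[C@@]2(C)[C@H](C(=O)OC(C)(C)C)[C@H](C(=O)OC(C)(C)C)[C@@]2(C)C(=O)CC2=C(C)C(=O)OC(C)(C)O2)OC(C)(C)OC1=O
F6 | step 1 | 1,2-dimethylcyclobutane-1,2-dicarboxylic anhydride fused anti at C3–C4 to a tetrahydrofuran ring (meso) | O1C(=O)[C@@]2(C)[C@H](CO3)[C@H](C3)[C@@]2(C)C1=O
F7 | step 1 | 1,2-dimethylcyclobutane-1,2-dicarboxylic anhydride fused anti at C3–C4 to a γ-butyrolactone ring (racemic) | O1C(=O)[C@@]2(C)[C@H](C(=O)O3)[C@H](C3)[C@@]2(C)C1=O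
F8 | step 1 | cis,trans,cis-1,2-dimethylcyclobutane-1,2,3,4-tetracarboxylic acid | OC(=O)[C@@]2(C)[C@H](C(=O)O)[C@H](C(=O)O)[C@@]2(C)C(=O)O
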